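## Retrosynthetic overview

1. Target 26 ⇐ 25 (free the phenol) ⇐ 24 (acetylate O6) ⇐ 23 (acidolysis of a chiral 1-arylethyl ether on O6). The hindered tertiary everninate on C7 is never made by esterifying C7–OH; it is carried in as an enol ester.
2. Ring B (C4a–C5–C6–C7–C8–C8a) ⇐ 1,3-acyl shift (C8 moves from C5 to C8a) of the 2-alkenylcyclobutanone 21 (ring C5–C6–C7–C8), then conjugation of the alkene into C4a=C8a.
3. 21 ⇐ thermal [2+2] of alkenylketene 20 (from dihydropyranylacetic acid 8, fragment 1) with the Z-configured enol ether/enol everninate 18 (fragment 2). This forms C7–C8 and C5–C6 and sets C6 and C7 in the same event.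
4. Ring A (the pyran, C3) is made first by a catalytic asymmetric hetero-Diels–Alder reaction (1 + 2 → 4). Ring order: ring A, then the four-membered ring, then ring B by ring expansion.
5. Enabling feature: ketone C8 lies between the fully substituted C7 and C8a, and C5 is the allylic CH2 of the C4a=C8a alkene shared by rings A and B. Ring B is therefore the acyl-shift isomer of a cyclobutanone in which C8 is bonded to C5, and the cis O6/O7 pair on C6–C7 is the imprint of a Z-enediol.

Key step: step 10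

Assumption 1: 9 (everninic acid) and 12 are taken as purchasable; 9 is otherwise one selective O-methylation and saponification away from methyl orsellinate.
Assumption 2: the antipodes written for BINOL (step 1) and for auxiliary alcohol 12 are those assumed to lead to 3S and to 6S,7S; the sense of induction is to be checked on a model, and the other, equally available antipode is used if it is the opposite.

## Route

### Fragment 1: ketene precursor 8

Step 1
Reactants: 1 (E)-1-methoxy-3-(trimethylsilyloxy)buta-1,3-diene; 2 (E)-but-2-enal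
Product: 4 (2S)-2-[(E)-prop-1-en-1-yl]-2,3-dihydro-4H-pyran-4-one, via Mukaiyama aldol adduct 3 (not isolated)
Conditions: Ti(OiPr)4/(S)-BINOL (1:1, 10 mol %), 4 Å MS, toluene, −20 °C; then TFA (cat.), CH2Cl2, 0 °C
Reagents that add atoms: none
Why: A catalytic asymmetric hetero-Diels–Alder reaction of the Mukaiyama aldol/cyclisation type should engage only the aldehyde C=O of the enal and set the future C3 stereocentre by catalyst control.

Step 2
Reactants: 4 (2S)-2-[(E)-prop-1-en-1-yl]-2,3-dihydro-4H-pyran-4-one; 5 tert-butyl acetate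
Product: 7 tert-butyl 2-[(2S)-4-hydroxy-2-[(E)-prop-1-en-1-yl]-3,4-dihydro-2H-pyran-4-yl]acetate (both C-4 epimers), via lithium enolate of tert-butyl acetate 6 (not isolated)
Conditions: LiN(iPr)2, THF, −78 °C; then 4, −78 °C; NH4Cl (aq)
Reagents that add atoms: none
Why: Aldol-type 1,2-addition of the ester enolate to the vinylogous ester carbonyl should attach the two carbons that become C5 and C8 to the future C4a; the new carbinol centre is erased in step 3.

Step 3
Reactants: 7 tert-butyl 2-[(2S)-4-hydroxy-2-[(E)-prop-1-en-1-yl]-3,4-dihydro-2H-pyran-4-yl]acetate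
Product: 8 2-[(2S)-2-[(E)-prop-1-en-1-yl]-3,6-dihydro-2H-pyran-4-yl]acetic acid
Conditions: Et3SiH, TFA, CH2Cl2, −40 → 20 °C
Reagents that add atoms: none
Why: Ionic hydrogenation with allylic transposition (reductive Ferrier-type rearrangement): the tertiary allylic alcohol should ionise to the ring oxocarbenium ion, Et3SiH should deliver hydride to the carbon next to oxygen (future C1) so that the alkene lands at C4a=C8a, and TFA also cleaves the tert-butyl ester.

### Fragment 2: Z-enediol derivative 18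

Step 4
Reactants: 9 2-hydroxy-4-methoxy-6-methylbenzoic acid (everninic acid)
Product: 10 triisopropylsilyl 4-methoxy-6-methyl-2-[(triisopropylsilyl)oxy]benzoate
Conditions: TIPSOTf (2.2 equiv), Et3N, CH2Cl2, 0 → 20 °C
Reagents that add atoms: triisopropylsilyl trifluoromethanesulfonate, CC(C)[Si](OS(=O)(=O)C(F)(F)F)(C(C)C)C(C)C
Why: Silylation of both acidic hydroxyls should protect the phenol as a hindered silyl ether that survives base, light and TFA, and turn the acid into a silyl ester for step 5.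

Step 5
Reactants: 10 triisopropylsilyl 4-methoxy-6-methyl-2-[(triisopropylsilyl)oxy]benzoate
Product: 11 4-methoxy-6-methyl-2-[(triisopropylsilyl)oxy]benzoyl chloride
Conditions: (COCl)2, DMF (cat.), CH2Cl2, 0 → 20 °C
Reagents that add atoms: oxalyl chloride, ClC(=O)C(Cl)=O
Why: Vilsmeier-type conversion of a silyl ester into the acid chloride runs under neutral conditions that should spare the aryl silyl ether.

Step 6
Reactants: 12 (1R)-1-(2,4,6-triisopropylphenyl)ethan-1-ol; 13 3-chloro-2-methylprop-1-ene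
Product: 14 1,3,5-triisopropyl-2-[(1R)-1-[(2-methylprop-2-en-1-yl)oxy]ethyl]benzene
Conditions: NaH, NaI (cat.), DMF, 0 → 40 °C
Reagents that add atoms: none
Why: Williamson ether synthesis on the sodium alkoxide with a reactive allylic chloride leaves the auxiliary stereocentre untouched.

Step 7
Reactants: 14 1,3,5-triisopropyl-2-[(1R)-1-[(2-methylprop-2-en-1-yl)oxy]ethyl]benzene
Product: 15 1-[(1R)-1-(2,4,6-triisopropylphenyl)ethoxy]propan-2-one
Conditions: O3, CH2Cl2/MeOH, −78 °C; then Me2S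
Reagents that add atoms: ozone, [O-][O+]=O
Why: Ozonolysis of the 1,1-disubstituted alkene with reductive work-up should give the methyl ketone, the hindered arene being inert at −78 °C.

Step 8
Reactants: 15 1-[(1R)-1-(2,4,6-triisopropylphenyl)ethoxy]propan-2-one
Product: 16 trimethyl{[(1Z)-1-[(1R)-1-(2,4,6-triisopropylphenyl)ethoxy]prop-1-en-2-yl]oxy}silane
Conditions: Me3SiOTf, Et3N, CH2Cl2, 0 → 20 °C
Reagents that add atoms: trimethylsilyl trifluoromethanesulfonate, C[Si](C)(C)OS(=O)(=O)C(F)(F)F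
Why: Silyl enol ether formation under equilibrating conditions should favour the more substituted, oxygen-conjugated enol ether, as the Z isomer with the two oxygens cis.

Step 9
Reactants: 16 trimethyl{[(1Z)-1-[(1R)-1-(2,4,6-triisopropylphenyl)ethoxy]prop-1-en-2-yl]oxy}silane; 11 4-methoxy-6-methyl-2-[(triisopropylsilyl)oxy]benzoyl chloride
Product: 18 (1Z)-1-[(1R)-1-(2,4,6-triisopropylphenyl)ethoxy]prop-1-en-2-yl 4-methoxy-6-methyl-2-[(triisopropylsilyl)oxy]benzoate, via lithium enolate 17 (not isolated)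
Conditions: MeLi, THF, 0 °C; then 11, DMPU, −78 → 0 °C
Reagents that add atoms: none
Why: Cleavage of the O–Si bond with MeLi gives the regio- and geometrically defined lithium enolate, and O-acylation by the hindered aroyl chloride should transfer the Z geometry to the enol ester, so the tertiary everninate is made without esterifying a tertiary alcohol.

### Union and endgame

Step 10
Reactants: 8 2-[(2S)-2-[(E)-prop-1-en-1-yl]-3,6-dihydro-2H-pyran-4-yl]acetic acid; 18 (1Z)-1-[(1R)-1-(2,4,6-triisopropylphenyl)ethoxy]prop-1-en-2-yl 4-methoxy-6-methyl-2-[(triisopropylsilyl)oxy]benzoate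
Product: 21 (1S,4S)-1-methyl-2-oxo-3-[(2S)-2-[(E)-prop-1-en-1-yl]-3,6-dihydro-2H-pyran-4-yl]-4-[(1R)-1-(2,4,6-triisopropylphenyl)ethoxy]cyclobutyl 4-methoxy-6-methyl-2-[(triisopropylsilyl)oxy]benzoate (either configuration at C-3), via acid chloride 19 (not isolated), via alkenylketene 20 (not isolated)
Conditions: (COCl)2, DMF (cat.), CH2Cl2, 0 → 20 °C, then evaporation; syringe-pump addition of 19 to 18 and Et3N in toluene, 60 °C
Reagents that add atoms: none
Why: Et3N dehydrochlorinates 19 to alkenylketene 20, whose C8=C5 bond should add across the enol ether double bond of 18 in a thermal, concerted but asynchronous [2+2] cycloaddition (the ketene–enol ether cycloaddition that gives 3-alkoxycyclobutanones, here with an alkenylketene and a chiral 1-arylethyl enol ether), forming C7–C8 and C5–C6 at once. The one ring closed is the cyclobutanone C5–C6–C7–C8, by the [π2s(alkene) + π2a(ketene)] mode, and not yet ring B. Regiochemistry comes from the alkene: the ether oxygen on C6 is the strong donor and the acyloxy group on C7 a weak one, so C7 is the nucleophilic carbon that bonds to the electrophilic ketene carbon C8, and the alkoxy-bearing C6 becomes C3 of the cyclobutanone, bonded to C5. C6 and C7 become stereocentres together: their cis relation is the suprafacial copy of the Z geometry of 18, and their absolute configuration (6S,7S) is to be fixed by the bulky 1-(2,4,6-triisopropylphenyl)ethyl group, which blocks one face of the enol ether, so the remote C3 centre is not asked to control anything. The new centre at C5 is left uncontrolled because C5 becomes sp2 in step 11. The step needs the ketene to choose the enol ether over the ring alkene, the propenyl group and a second ketene molecule, which the donor oxygen of 18 and the slow addition of 19 (low stationary ketene concentration) are meant to secure.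

Step 11
Reactants: 21 (1S,4S)-1-methyl-2-oxo-3-[(2S)-2-[(E)-prop-1-en-1-yl]-3,6-dihydro-2H-pyran-4-yl]-4-[(1R)-1-(2,4,6-triisopropylphenyl)ethoxy]cyclobutyl 4-methoxy-6-methyl-2-[(triisopropylsilyl)oxy]benzoate
Product: 22 (3S,6S,7S)-7-methyl-8-oxo-3-[(E)-prop-1-en-1-yl]-6-[(1R)-1-(2,4,6-triisopropylphenyl)ethoxy]-3,4,6,7,8,8a-hexahydro-1H-isochromen-7-yl 4-methoxy-6-methyl-2-[(triisopropylsilyl)oxy]benzoate (either configuration at C-8a)
Conditions: hν (λ > 300 nm, Pyrex filter), degassed benzene, 15 °C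
Reagents that add atoms: none
Why: Photochemical 1,3-acyl shift of a β,γ-unsaturated ketone (Norrish type I cleavage of the C8–C5 bond to an acyl/allyl radical pair and recombination at C8a), i.e. the vinylcyclobutanone-to-cyclohexenone ring expansion, should close ring B with relief of ring strain and touch neither C6 nor C7.

Step 12
Reactants: 22 (3S,6S,7S)-7-methyl-8-oxo-3-[(E)-prop-1-en-1-yl]-6-[(1R)-1-(2,4,6-triisopropylphenyl)ethoxy]-3,4,6,7,8,8a-hexahydro-1H-isochromen-7-yl 4-methoxy-6-methyl-2-[(triisopropylsilyl)oxy]benzoate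
Product: 23 (3S,6S,7S)-7-methyl-8-oxo-3-[(E)-prop-1-en-1-yl]-6-[(1R)-1-(2,4,6-triisopropylphenyl)ethoxy]-3,4,5,6,7,8-hexahydro-1H-isochromen-7-yl 4-methoxy-6-methyl-2-[(triisopropylsilyl)oxy]benzoate
Conditions: DBU (0.2 equiv), CH2Cl2, 0 °C
Reagents that add atoms: none
Why: Base-catalysed conjugation of the β,γ-unsaturated ketone through its dienolate should move the alkene to the tetrasubstituted C4a=C8a position and erase the C8a centre, the ether on C6 being too poor a leaving group to be eliminated.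

Step 13
Reactants: 23 (3S,6S,7S)-7-methyl-8-oxo-3-[(E)-prop-1-en-1-yl]-6-[(1R)-1-(2,4,6-triisopropylphenyl)ethoxy]-3,4,5,6,7,8-hexahydro-1H-isochromen-7-yl 4-methoxy-6-methyl-2-[(triisopropylsilyl)oxy]benzoate
Product: 24 (3S,6S,7S)-6-hydroxy-7-methyl-8-oxo-3-[(E)-prop-1-en-1-yl]-3,4,5,6,7,8-hexahydro-1H-isochromen-7-yl 4-methoxy-6-methyl-2-[(triisopropylsilyl)oxy]benzoate
Conditions: TFA, CH2Cl2, 0 °C; NaHCO3 (aq)
Reagents that add atoms: none
Why: Acidolysis (SN1) of the 1-arylethyl ether should release the C6 hydroxyl through the stabilised benzylic cation, while the aryl silyl ether, the esters and the enone survive.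

Step 14
Reactants: 24 (3S,6S,7S)-6-hydroxy-7-methyl-8-oxo-3-[(E)-prop-1-en-1-yl]-3,4,5,6,7,8-hexahydro-1H-isochromen-7-yl 4-methoxy-6-methyl-2-[(triisopropylsilyl)oxy]benzoate
Product: 25 (3S,6S,7S)-6-acetoxy-7-methyl-8-oxo-3-[(E)-prop-1-en-1-yl]-3,4,5,6,7,8-hexahydro-1H-isochromen-7-yl 4-methoxy-6-methyl-2-[(triisopropylsilyl)oxy]benzoate
Conditions: Ac2O, pyridine, DMAP (cat.), CH2Cl2, 0 → 20 °C
Reagents that add atoms: acetic anhydride, CC(=O)OC(C)=O
Why: DMAP-catalysed acetylation of the secondary alcohol; the di-ortho-substituted benzoate on C7 should be too hindered to migrate to O6.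

Step 15
Reactants: 25 (3S,6S,7S)-6-acetoxy-7-methyl-8-oxo-3-[(E)-prop-1-en-1-yl]-3,4,5,6,7,8-hexahydro-1H-isochromen-7-yl 4-methoxy-6-methyl-2-[(triisopropylsilyl)oxy]benzoate
Product: 26 (3S,6S,7S)-6-acetoxy-7-methyl-8-oxo-3-[(E)-prop-1-en-1-yl]-3,4,5,6,7,8-hexahydro-1H-isochromen-7-yl 2-hydroxy-4-methoxy-6-methylbenzoate (CNP0223989.1)
Conditions: HF·pyridine, THF, 0 → 20 °C
Reagents that add atoms: none
Why: Fluoride cleavage of the aryl silyl ether under acidic, buffered conditions should free the phenol without touching the acetate or the base-sensitive β-acetoxy enone.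

## Compound list

1 | (E)-1-methoxy-3-(trimethylsilyloxy)buta-1,3-diene | CO/C=C/C(=C)O[Si](C)(C)C | starting material
2 | (E)-but-2-enal | C/C=C/C=O | starting material
3 | (5S,1E,6E)-1-methoxy-5-(trimethylsilyloxy)octa-1,6-dien-3-one | CO/C=C/C(=O)C[C@H](O[Si](C)(C)C)/C=C/C | intermediate
4 | (2S)-2-[(E)-prop-1-en-1-yl]-2,3-dihydro-4H-pyran-4-one | C/C=C/[C@@H]1CC(=O)C=CO1 | intermediate
5 | tert-butyl acetate | CC(=O)OC(C)(C)C | starting material
6 | lithium 1-tert-butoxyethen-1-olate | C=C([O-])OC(C)(C)C.[Li+] | intermediate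
7 | tert-butyl 2-[(2S)-4-hydroxy-2-[(E)-prop-1-en-1-yl]-3,4-dihydro-2H-pyran-4-yl]acetate | CC(C)(C)OC(=O)CC1(O)C=CO[C@H](/C=C/C)C1 | intermediate
8 | 2-[(2S)-2-[(E)-prop-1-en-1-yl]-3,6-dihydro-2H-pyran-4-yl]acetic acid | OC(=O)CC1=CCO[C@H](/C=C/C)C1 | intermediate
9 | 2-hydroxy-4-methoxy-6-methylbenzoic acid | Cc1cc(OC)cc(O)c1C(=O)O | starting material
10 | triisopropylsilyl 4-methoxy-6-methyl-2-[(triisopropylsilyl)oxy]benzoate | Cc1cc(OC)cc(O[Si](C(C)C)(C(C)C)C(C)C)c1C(=O)O[Si](C(C)C)(C(C)C)C(C)C | intermediate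
11 | 4-methoxy-6-methyl-2-[(triisopropylsilyl)oxy]benzoyl chloride | Cc1cc(OC)cc(O[Si](C(C)C)(C(C)C)C(C)C)c1C(Cl)=O | intermediate
12 | (1R)-1-(2,4,6-triisopropylphenyl)ethan-1-ol | C[C@@H](O)c1c(C(C)C)cc(C(C)C)cc1C(C)C | starting material
13 | 3-chloro-2-methylprop-1-ene | CC(=C)CCl | starting material
14 | 1,3,5-triisopropyl-2-[(1R)-1-[(2-methylprop-2-en-1-yl)oxy]ethyl]benzene | C[C@@H](OCC(C)=C)c1c(C(C)C)cc(C(C)C)cc1C(C)C | intermediate
15 | 1-[(1R)-1-(2,4,6-triisopropylphenyl)ethoxy]propan-2-one | C[C@@H](OCC(C)=O)c1c(C(C)C)cc(C(C)C)cc1C(C)C | intermediate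
16 | trimethyl{[(1Z)-1-[(1R)-1-(2,4,6-triisopropylphenyl)ethoxy]prop-1-en-2-yl]oxy}silane | C/C(O[Si](C)(C)C)=C/O[C@H](C)c1c(C(C)C)cc(C(C)C)cc1C(C)C | intermediate
17 | lithium (1Z)-1-[(1R)-1-(2,4,6-triisopropylphenyl)ethoxy]prop-1-en-2-olate | C/C([O-])=C/O[C@H](C)c1c(C(C)C)cc(C(C)C)cc1C(C)C.[Li+] | intermediate
18 | (1Z)-1-[(1R)-1-(2,4,6-triisopropylphenyl)ethoxy]prop-1-en-2-yl 4-methoxy-6-methyl-2-[(triisopropylsilyl)oxy]benzoate | C/C(OC(=O)c1c(C)cc(OC)cc1O[Si](C(C)C)(C(C)C)C(C)C)=C/O[C@H](C)c1c(C(C)C)cc(C(C)C)cc1C(C)C | intermediate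
19 | 2-[(2S)-2-[(E)-prop-1-en-1-yl]-3,6-dihydro-2H-pyran-4-yl]acetyl chloride | ClC(=O)CC1=CCO[C@H](/C=C/C)C1 | intermediate
20 | 2-[(2S)-2-[(E)-prop-1-en-1-yl]-3,6-dihydro-2H-pyran-4-yl]ethen-1-one (alkenylketene) | O=C=CC1=CCO[C@H](/C=C/C)C1 | intermediate
21 | (1S,4S)-1-methyl-2-oxo-3-[(2S)-2-[(E)-prop-1-en-1-yl]-3,6-dihydro-2H-pyran-4-yl]-4-[(1R)-1-(2,4,6-triisopropylphenyl)ethoxy]cyclobutyl 4-methoxy-6-methyl-2-[(triisopropylsilyl)oxy]benzoate | O=C1[C@@](C)(OC(=O)c2c(C)cc(OC)cc2O[Si](C(C)C)(C(C)C)C(C)C)[C@@H](O[C@H](C)c2c(C(C)C)cc(C(C)C)cc2C(C)C)C1C3=CCO[C@H](/C=C/C)C3 | intermediate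
22 | (3S,6S,7S)-7-methyl-8-oxo-3-[(E)-prop-1-en-1-yl]-6-[(1R)-1-(2,4,6-triisopropylphenyl)ethoxy]-3,4,6,7,8,8a-hexahydro-1H-isochromen-7-yl 4-methoxy-6-methyl-2-[(triisopropylsilyl)oxy]benzoate | C/C=C/[C@@H]1CC2=C[C@H](O[C@H](C)c3c(C(C)C)cc(C(C)C)cc3C(C)C)[C@](C)(OC(=O)c3c(C)cc(OC)cc3O[Si](C(C)C)(C(C)C)C(C)C)C(=O)C2CO1 | intermediate
23 | (3S,6S,7S)-7-methyl-8-oxo-3-[(E)-prop-1-en-1-yl]-6-[(1R)-1-(2,4,6-triisopropylphenyl)ethoxy]-3,4,5,6,7,8-hexahydro-1H-isochromen-7-yl 4-methoxy-6-methyl-2-[(triisopropylsilyl)oxy]benzoate | C/C=C/[C@@H]1CC2=C(CO1)C(=O)[C@@](C)(OC(=O)c1c(C)cc(OC)cc1O[Si](C(C)C)(C(C)C)C(C)C)[C@@H](O[C@H](C)c1c(C(C)C)cc(C(C)C)cc1C(C)C)C2 | intermediate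
24 | (3S,6S,7S)-6-hydroxy-7-methyl-8-oxo-3-[(E)-prop-1-en-1-yl]-3,4,5,6,7,8-hexahydro-1H-isochromen-7-yl 4-methoxy-6-methyl-2-[(triisopropylsilyl)oxy]benzoate | C/C=C/[C@@H]1CC2=C(CO1)C(=O)[C@@](C)(OC(=O)c1c(C)cc(OC)cc1O[Si](C(C)C)(C(C)C)C(C)C)[C@@H](O)C2 | intermediate
25 | (3S,6S,7S)-6-acetoxy-7-methyl-8-oxo-3-[(E)-prop-1-en-1-yl]-3,4,5,6,7,8-hexahydro-1H-isochromen-7-yl 4-methoxy-6-methyl-2-[(triisopropylsilyl)oxy]benzoate | C/C=C/[C@@H]1CC2=C(CO1)C(=O)[C@@](C)(OC(=O)c1c(C)cc(OC)cc1O[Si](C(C)C)(C(C)C)C(C)C)[C@@H](OC(C)=O)C2 | intermediate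
26 | (3S,6S,7S)-6-acetoxy-7-methyl-8-oxo-3-[(E)-prop-1-en-1-yl]-3,4,5,6,7,8-hexahydro-1H-isochromen-7-yl 2-hydroxy-4-methoxy-6-methylbenzoate | C/C=C/[C@@H]1CC2=C(CO1)C(=O)[C@@](C)(OC(=O)c1c(C)cc(OC)cc1O)[C@@H](OC(C)=O)C2 | target

## Step count and risks

Total step count: 15. Longest linear sequence: 10 steps (steps 6, 7, 8, 9, 10, 11, 12, 13, 14, 15).

Three steps most likely to fail:

Step 10. The alkenylketene may dimerise or close electrocyclically to a cyclobutenone faster than the hindered, trisubstituted enol ether captures it, and facial discrimination by the auxiliary may erode at the temperature that capture needs. The fallback raises the electrophilicity of the ketene instead of the temperature, using an α-chloroketene and reductive dechlorination. It sets out from 8: dianion formation (LiN(iPr)2, 2 equiv, THF, −78 °C) and α-chlorination with CCl4 should give 2-chloro-2-[(2S)-2-[(E)-prop-1-en-1-yl]-3,6-dihydro-2H-pyran-4-yl]acetic acid F1, and oxalyl chloride its acid chloride F2. Et3N in the presence of 18 at 0–20 °C would generate the chloro(alkenyl)ketene F3, which should add with the same regiochemistry and facial sense to give the α-chlorocyclobutanone F4. Zinc–copper couple with NH4Cl in MeOH removes the chlorine, and the route is rejoined at 21.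

Step 11. After the Norrish type I cleavage the acyl/allyl radical pair may lose carbon monoxide or fragment back to ketene and enol ether instead of recombining at C8a, and the aryl ester may absorb much of the light. The fallback is the anion-accelerated 1,3-shift at the alcohol oxidation level. It sets out from 21: NaBH4 (MeOH, −20 °C) should give the cyclobutanol F5, and KH with 18-crown-6 in THF (0–20 °C) should trigger the alkoxide-accelerated vinylcyclobutane-to-cyclohexene rearrangement to the cyclohex-3-enol F6, the hindered benzoate being relied on not to migrate. Oxidation with Dess–Martin periodinane returns the route to 22.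

Step 3. Hydride may be delivered to the C4a end of the allyl oxocarbenium ion (giving the enol ether isomer), or the doubly activated allylic C3–O bond may ionise in TFA with ring opening and loss of the C3 configuration. The fallback avoids the cation. It sets out from 4: conjugate reduction with LiBH(sBu)3 and trapping of the regiodefined enolate with PhNTf2 should give (2S)-2-[(E)-prop-1-en-1-yl]-3,6-dihydro-2H-pyran-4-yl trifluoromethanesulfonate F7. Negishi coupling with commercial (2-tert-butoxy-2-oxoethyl)zinc bromide and Pd(PPh3)4 (cat.) in THF should give tert-butyl 2-[(2S)-2-[(E)-prop-1-en-1-yl]-3,6-dihydro-2H-pyran-4-yl]acetate F8, and TFA in CH2Cl2 at 0 °C returns the route to 8.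

Further compounds
F1 | step 10 | 2-chloro-2-[(2S)-2-[(E)-prop-1-en-1-yl]-3,6-dihydro-2H-pyran-4-yl]acetic acid | OC(=O)C(Cl)C1=CCO[C@H](/C=C/C)C1
F2 | step 10 | 2-chloro-2-[(2S)-2-[(E)-prop-1-en-1-yl]-3,6-dihydro-2H-pyran-4-yl]acetyl chloride | ClC(=O)C(Cl)C1=CCO[C@H](/C=C/C)C1
F3 | step 10 | 2-chloro-2-[(2S)-2-[(E)-prop-1-en-1-yl]-3,6-dihydro-2H-pyran-4-yl]ethen-1-one (chloroketene) | O=C=C(Cl)C1=CCO[C@H](/C=C/C)C1
F4 | step 10 | α-chloro analogue of 21 (chlorine on the ring carbon that carries the dihydropyranyl group) | O=C1[C@@](C)(OC(=O)c2c(C)cc(OC)cc2O[Si](C(C)C)(C(C)C)C(C)C)[C@@H](O[C@H](C)c2c(C(C)C)cc(C(C)C)cc2C(C)C)C1(Cl)C3=CCO[C@H](/C=C/C)C3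
F5 | step 11 | cyclobutanol from reduction of the ketone of 21 (other centres as in 21) | OC1[C@@](C)(OC(=O)c2c(C)cc(OC)cc2O[Si](C(C)C)(C(C)C)C(C)C)[C@@H](O[C@H](C)c2c(C(C)C)cc(C(C)C)cc2C(C)C)C1C3=CCO[C@H](/C=C/C)C3
F6 | step 11 | 8-hydroxy analogue of 22 (cyclohex-3-enol; other centres as in 22) | C/C=C/[C@@H]1CC2=C[C@H](O[C@H](C)c3c(C(C)C)cc(C(C)C)cc3C(C)C)[C@](C)(OC(=O)c3c(C)cc(OC)cc3O[Si](C(C)C)(C(C)C)C(C)C)C(O)C2CO1
F7 | step 3 | (2S)-2-[(E)-prop-1-en-1-yl]-3,6-dihydro-2H-pyran-4-yl trifluoromethanesulfonate | C/C=C/[C@@H]1CC(OS(=O)(=O)C(F)(F)F)=CCO1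
F8 | step 3 | tert-butyl 2-[(2S)-2-[(E)-prop-1-en-1-yl]-3,6-dihydro-2H-pyran-4-yl]acetate | CC(C)(C)OC(=O)CC1=CCO[C@H](/C=C/C)C1
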